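**Strategy.** The 14-membered ring is closed last, at the C9–C10 bond of the trans-9,10-diol (cembrane numbering: C1 carries the isopropenyl group, C14 the acetate). Both carbinol carbons are allylic, each flanked by an E-trisubstituted olefin (C7=C8, C11=C12), so the diol is the retron of a reductive coupling of two enals. A titanium-mediated intramolecular pinacol coupling of the acyclic (14S)-acetoxy 9,10-dialdehyde should form the carbocycle, the C–C bond and both carbinol stereocentres in one operation. The dialdehyde comes from a Negishi union of a C3–C9 alkenylalane with a C10–C14/C1–C2 (Z)-vinyl iodide made by asymmetric vinylogous aldol addition and anti-carbomagnesiation.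

Key step: step 11

Assumption: the (S,S) antipode of the bisphosphoramide in step 2 is the one expected to expose the Si face of the ynal (the mirror-image catalyst is used if a first run shows the opposite sense), and the enol ether geometry of 2 is immaterial.

**Step 1**
Reactants: 1 methyl 3-methylbut-2-enoate
Product: 2 tert-butyl[(1-methoxy-3-methylbuta-1,3-dien-1-yl)oxy]dimethylsilane
Conditions: LDA, THF, −78 °C; TBSCl, DMPU, −78 °C → rt
Reagents that add atoms: tert-butyldimethylsilyl chloride, CC(C)(C)[Si](C)(C)Cl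
Why: Kinetic γ-deprotonation of the senecioate ester and O-silylation of the extended enolate give the silyl dienol ether (silyl ketene acetal formation); no stereocentre is formed.

**Step 2**
Reactants: 2 tert-butyl[(1-methoxy-3-methylbuta-1,3-dien-1-yl)oxy]dimethylsilane; 3 3-(trimethylsilyl)prop-2-ynal
Product: 4 methyl (2E,5S)-5-hydroxy-3-methyl-7-(trimethylsilyl)hept-2-en-6-ynoate
Conditions: SiCl4 (1.1 equiv), (S,S)-binaphthyldiamine-derived bisphosphoramide (5 mol %), iPr2NEt (10 mol %), CH2Cl2, −78 °C; aq. KF/NaHCO3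
Reagents that add atoms: none
Why: Catalytic enantioselective vinylogous Mukaiyama aldol addition (chiral Lewis base-activated SiCl4): the dienolate reacts at its γ-carbon with the ynal held in the chiral trichlorosilyl cation complex, Si-face attack setting the carbinol centre as S (the future C14) and the open transition state giving the E-enoate.

**Step 3**
Reactants: 4 methyl (2E,5S)-5-hydroxy-3-methyl-7-(trimethylsilyl)hept-2-en-6-ynoate
Product: 5 (2E,5S)-3-methyl-7-(trimethylsilyl)hept-2-en-6-yne-1,5-diol
Conditions: DIBAL-H (3.5 equiv), CH2Cl2, −78 → 0 °C; Rochelle salt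
Reagents that add atoms: none
Why: DIBAL-H reduces the conjugated ester 1,2 to the allylic alcohol (ester reduction) without touching the silylalkyne, the E-olefin or the stereocentre.

**Step 4**
Reactants: 5 (2E,5S)-3-methyl-7-(trimethylsilyl)hept-2-en-6-yne-1,5-diol
Product: 6 (2E,5S)-3-methylhept-2-en-6-yne-1,5-diol
Conditions: K2CO3, MeOH, rt
Reagents that add atoms: none
Why: Base-mediated methanolysis of the alkynyl C–Si bond (protodesilylation) frees the terminal alkyne needed for the carbometallation.

**Step 5**
Reactants: 6 (2E,5S)-3-methylhept-2-en-6-yne-1,5-diol; 7 isopropenylmagnesium bromide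
Product: 9 (2E,5S,6Z)-7-iodo-3-methyl-6-(prop-1-en-2-yl)hepta-2,6-diene-1,5-diol, via alkenylmagnesium chelate 8 (not isolated)
Conditions: 7 (4.5 equiv), CuI (20 mol %), THF, 0 °C → rt; then I2, −40 → 0 °C; aq. NH4Cl/Na2S2O3
Reagents that add atoms: iodine, II
Why: Copper-catalysed anti-carbomagnesiation of a propargylic alcohol: the magnesium alkoxide directs the isopropenyl group to the internal alkyne carbon through a five-membered oxamagnesacycle, so magnesium, and then iodine with retention, sits cis to the carbinol and fixes the Z geometry of the future C1=C2 bond.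

**Step 6**
Reactants: 10 pent-4-yn-1-ol; 11 ethyl 2-(triphenyl-λ5-phosphanylidene)propanoate
Product: 13 ethyl (2E)-2-methylhept-2-en-6-ynoate, via pent-4-ynal 12 (not isolated)
Conditions: (COCl)2, DMSO, CH2Cl2, −78 °C; Et3N; then 11, −78 °C → rt
Reagents that add atoms: none
Why: Swern oxidation followed in the same flask by Wittig olefination with the α-methyl stabilised ylide avoids isolating the volatile aldehyde and should give the E-trisubstituted enoate.

**Step 7**
Reactants: 13 ethyl (2E)-2-methylhept-2-en-6-ynoate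
Product: 14 (2E)-2-methylhept-2-en-6-yn-1-ol
Conditions: DIBAL-H (2.2 equiv), CH2Cl2, −78 °C; Rochelle salt
Reagents that add atoms: none
Why: DIBAL-H 1,2-reduction of the enoate gives the allylic alcohol with the E geometry retained.

**Step 8**
Reactants: 14 (2E)-2-methylhept-2-en-6-yn-1-ol; 9 (2E,5S,6Z)-7-iodo-3-methyl-6-(prop-1-en-2-yl)hepta-2,6-diene-1,5-diol
Product: 16 (2E,5S,6Z,8E,12E)-3,9,13-trimethyl-6-(prop-1-en-2-yl)tetradeca-2,6,8,12-tetraene-1,5,14-triol, via alkenyldimethylalane 15 (not isolated)
Conditions: 14, Me3Al (4 equiv), Cp2ZrCl2 (0.3 equiv), (CH2Cl)2, 0 °C → rt; then 9 (pretreated with Me3Al, 2 equiv, THF, 0 °C), ZnCl2 (1 equiv), Pd(PPh3)4 (5 mol %), THF, rt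
Reagents that add atoms: trimethylaluminium, C[Al](C)C
Why: Zirconium-catalysed syn-methylalumination of the terminal alkyne places aluminium and the new methyl cis, and the Pd/Zn-mediated Negishi coupling proceeds with retention at both sp2 carbons to give the (6Z,8E)-diene, the three hydroxyls being held as aluminium alkoxides.

**Step 9**
Reactants: 16 (2E,5S,6Z,8E,12E)-3,9,13-trimethyl-6-(prop-1-en-2-yl)tetradeca-2,6,8,12-tetraene-1,5,14-triol
Product: 17 (2E,5S,6Z,8E,12E)-5-hydroxy-3,9,13-trimethyl-6-(prop-1-en-2-yl)tetradeca-2,6,8,12-tetraenedial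
Conditions: TEMPO (20 mol %), PhI(OAc)2 (2.3 equiv), CH2Cl2, 0 °C → rt
Reagents that add atoms: none
Why: Oxoammonium (TEMPO/PhI(OAc)2) oxidation is selective for the two unhindered primary allylic alcohols over the hindered secondary allylic C5 alcohol and stops at the enals without E/Z erosion.

**Step 10**
Reactants: 17 (2E,5S,6Z,8E,12E)-5-hydroxy-3,9,13-trimethyl-6-(prop-1-en-2-yl)tetradeca-2,6,8,12-tetraenedial
Product: 18 (2E,5S,6Z,8E,12E)-3,9,13-trimethyl-1,14-dioxo-6-(prop-1-en-2-yl)tetradeca-2,6,8,12-tetraen-5-yl acetate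
Conditions: Ac2O, pyridine, DMAP (cat.), CH2Cl2, 0 °C
Reagents that add atoms: acetic anhydride, CC(=O)OC(C)=O
Why: DMAP-catalysed acylation of the only remaining hydroxyl, run briefly at 0 °C to limit vinylogous β-elimination of the δ-acetoxy enal.

**Step 11**
Reactants: 18 (2E,5S,6Z,8E,12E)-3,9,13-trimethyl-1,14-dioxo-6-(prop-1-en-2-yl)tetradeca-2,6,8,12-tetraen-5-yl acetate
Product: 19 (1S,2Z,4E,8E,10R,11R,12E)-10,11-dihydroxy-5,9,13-trimethyl-2-(prop-1-en-2-yl)cyclotetradeca-2,4,8,12-tetraen-1-yl acetate
Conditions: TiCl3(DME)1.5 (12 equiv), Zn–Cu (30 equiv), DME, reflux, then 25 °C; 18 added by syringe pump over 30 h (final concentration about 3 mM); 20% aq. K2CO3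
Reagents that add atoms: none
Why: Low-valent titanium from TiCl3(DME)1.5 and Zn–Cu transfers one electron to each enal carbonyl, and the two titanium-bound ketyl radicals couple at the carbonyl carbons C9 and C10 on the metal template to a titanium 9,10-diolate that is not deoxygenated at room temperature and is hydrolysed on work-up (intramolecular pinacol coupling, McMurry-type). The closest known reaction type is the titanium-induced pinacol macrocyclisation of acyclic dialdehydes and keto aldehydes to 14-membered cembranoid 1,2-diols. The ring closed is the 14-membered carbocycle, exo-trig at both termini (both C=O bonds lie outside the new ring), and slow addition at high dilution keeps the coupling intramolecular. The relative configuration at C9/C10 (trans, threo) is controlled by the titanium template, which holds the two oxygens syn while the alkenyl arms sit anti; the absolute sense (9R,10R) has to come from the C14 acetoxy stereocentre, relayed through the conformation of the closing ring, in which the E-trisubstituted olefin planes stand perpendicular to the ring and the C14 substituent points outward. The step needs head-to-head 1,2-coupling rather than coupling at the β-carbons, which the substituted C7 and fully substituted C12 favour, and survival of the C14 acetate, which the room-temperature reagent should allow. The 1,5-induction from C14 is the least secured selectivity and is treated below.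

**Compound list**
1 | methyl 3-methylbut-2-enoate | COC(=O)C=C(C)C | starting material
2 | tert-butyl[(1-methoxy-3-methylbuta-1,3-dien-1-yl)oxy]dimethylsilane | C=C(C)C=C(OC)O[Si](C)(C)C(C)(C)C | intermediate
3 | 3-(trimethylsilyl)prop-2-ynal | C[Si](C)(C)C#CC=O | starting material
4 | methyl (2E,5S)-5-hydroxy-3-methyl-7-(trimethylsilyl)hept-2-en-6-ynoate | COC(=O)/C=C(\C)C[C@H](O)C#C[Si](C)(C)C | intermediate
5 | (2E,5S)-3-methyl-7-(trimethylsilyl)hept-2-en-6-yne-1,5-diol | OC/C=C(\C)C[C@H](O)C#C[Si](C)(C)C | intermediate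
6 | (2E,5S)-3-methylhept-2-en-6-yne-1,5-diol | OC/C=C(\C)C[C@H](O)C#C | intermediate
7 | isopropenylmagnesium bromide | C=C(C)[Mg]Br | starting material
8 | bis(bromomagnesium) alkoxide of (2E,5S,6Z)-7-(bromomagnesio)-3-methyl-6-(prop-1-en-2-yl)hepta-2,6-diene-1,5-diol | Br[Mg]OC/C=C(\C)C[C@H](O[Mg]Br)/C(=C\[Mg]Br)C(C)=C | intermediate
9 | (2E,5S,6Z)-7-iodo-3-methyl-6-(prop-1-en-2-yl)hepta-2,6-diene-1,5-diol | OC/C=C(\C)C[C@H](O)/C(=C\I)C(C)=C | intermediate
10 | pent-4-yn-1-ol | OCCCC#C | starting material
11 | ethyl 2-(triphenyl-λ5-phosphanylidene)propanoate | CCOC(=O)C(C)=P(c1ccccc1)(c1ccccc1)c1ccccc1 | starting material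
12 | pent-4-ynal | O=CCCC#C | intermediate
13 | ethyl (2E)-2-methylhept-2-en-6-ynoate | CCOC(=O)/C(C)=C/CCC#C | intermediate
14 | (2E)-2-methylhept-2-en-6-yn-1-ol | OC/C(C)=C/CCC#C | intermediate
15 | dimethylaluminium alkoxide of (2E,6E)-7-(dimethylalumanyl)-2,6-dimethylhepta-2,6-dien-1-ol | C[Al](C)/C=C(\C)CC/C=C(\C)CO[Al](C)C | intermediate
16 | (2E,5S,6Z,8E,12E)-3,9,13-trimethyl-6-(prop-1-en-2-yl)tetradeca-2,6,8,12-tetraene-1,5,14-triol | C=C(C)/C(=C/C=C(\C)CC/C=C(\C)CO)[C@@H](O)C/C(C)=C/CO | intermediate
17 | (2E,5S,6Z,8E,12E)-5-hydroxy-3,9,13-trimethyl-6-(prop-1-en-2-yl)tetradeca-2,6,8,12-tetraenedial | C=C(C)/C(=C/C=C(\C)CC/C=C(\C)C=O)[C@@H](O)C/C(C)=C/C=O | intermediate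
18 | (2E,5S,6Z,8E,12E)-3,9,13-trimethyl-1,14-dioxo-6-(prop-1-en-2-yl)tetradeca-2,6,8,12-tetraen-5-yl acetate | C=C(C)/C(=C/C=C(\C)CC/C=C(\C)C=O)[C@@H](OC(C)=O)C/C(C)=C/C=O | intermediate
19 | (1S,2Z,4E,8E,10R,11R,12E)-10,11-dihydroxy-5,9,13-trimethyl-2-(prop-1-en-2-yl)cyclotetradeca-2,4,8,12-tetraen-1-yl acetate | C=C(C)/C1=C/C=C(\C)CC/C=C(\C)[C@@H](O)[C@H](O)/C=C(\C)C[C@@H]1OC(C)=O | target

**Step count.** Total: 11 steps. Longest linear sequence: 9 steps (steps 1–5, then 8–11); steps 6–7 form the second branch.

**Steps most likely to fail**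

1. Step 11. The relay of chirality from C14 to the closing C9–C10 bond may be weak, so that both trans-diols and some cis-diol form; partial deoxygenation to the olefin or reductive loss of the allylic acetate may also occur. The fallback sets out from 18 and comes back at 19, moving the control of both carbinol centres from the substrate to a catalyst. The same titanium closure is run on 18 without regard to facial selectivity, and the whole mixture of macrocyclic 9,10-diol stereoisomers F1 is oxidised under neutral conditions (IBX, DMSO/EtOAc, rt) to the macrocyclic 9,10-dione F2, which erases both centres. F2 is then reduced twice, 1,2-selectively, under catalyst control (Corey–Bakshi–Shibata oxazaborolidine with catecholborane, toluene, −78 °C, antipode chosen for 9R,10R) to give 19.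

2. Step 2. Enantiofacial discrimination on the slender ynal may be poor, or α-attack and conjugate addition may compete. The fallback sets out from 2 and 3 and comes back at 4, replacing asymmetric C–C bond formation by asymmetric reduction. An achiral vinylogous Mukaiyama aldol addition (BF3·OEt2, CH2Cl2, −78 °C) should give the racemic hydroxy ester F3. Dess–Martin oxidation should give the alkynyl ketone F4, and asymmetric transfer hydrogenation of the ynone (RuCl[(S,S)-TsDPEN](p-cymene), iPrOH, rt) is expected to give (S)-configured 4.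

3. Step 9. The oxidation may not stop at the primary alcohols, giving the cross-conjugated C5 ketone, and the δ-acetoxy enal formed in step 10 may undergo base-induced vinylogous elimination. The fallback sets out from 16 and comes back at 18, differentiating the hydroxyls by protection instead of by oxidant selectivity. The two primary allylic alcohols are silylated (TBSCl, imidazole, CH2Cl2, −20 °C) to the bis-silyl ether F5, and the secondary alcohol is acetylated (Ac2O, pyridine, DMAP) to the acetate F6. Desilylation (HF·pyridine, pyridine, THF) gives the acetoxy diol F7, and neutral oxidation of both allylic alcohols (MnO2, CH2Cl2) gives 18 without exposing the acetoxy dialdehyde to base.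

**Further compounds**
F1 | step 11 | (1S,2Z,4E,8E,12E)-10,11-dihydroxy-5,9,13-trimethyl-2-(prop-1-en-2-yl)cyclotetradeca-2,4,8,12-tetraen-1-yl acetate, mixture of C10/C11 stereoisomers | C=C(C)/C1=C/C=C(\C)CC/C=C(\C)C(O)C(O)/C=C(\C)C[C@@H]1OC(C)=O
F2 | step 11 | (1S,2Z,4E,8E,12E)-5,9,13-trimethyl-10,11-dioxo-2-(prop-1-en-2-yl)cyclotetradeca-2,4,8,12-tetraen-1-yl acetate | C=C(C)/C1=C/C=C(\C)CC/C=C(\C)C(=O)C(=O)/C=C(\C)C[C@@H]1OC(C)=O
F3 | step 2 | methyl (2E)-5-hydroxy-3-methyl-7-(trimethylsilyl)hept-2-en-6-ynoate, racemic | COC(=O)/C=C(\C)CC(O)C#C[Si](C)(C)C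
F4 | step 2 | methyl (2E)-3-methyl-5-oxo-7-(trimethylsilyl)hept-2-en-6-ynoate | COC(=O)/C=C(\C)CC(=O)C#C[Si](C)(C)C
F5 | step 9 | (2E,5S,6Z,8E,12E)-1,14-bis[(tert-butyldimethylsilyl)oxy]-3,9,13-trimethyl-6-(prop-1-en-2-yl)tetradeca-2,6,8,12-tetraen-5-ol | C=C(C)/C(=C/C=C(\C)CC/C=C(\C)CO[Si](C)(C)C(C)(C)C)[C@@H](O)C/C(C)=C/CO[Si](C)(C)C(C)(C)C
F6 | step 9 | (2E,5S,6Z,8E,12E)-1,14-bis[(tert-butyldimethylsilyl)oxy]-3,9,13-trimethyl-6-(prop-1-en-2-yl)tetradeca-2,6,8,12-tetraen-5-yl acetate | C=C(C)/C(=C/C=C(\C)CC/C=C(\C)CO[Si](C)(C)C(C)(C)C)[C@@H](OC(C)=O)C/C(C)=C/CO[Si](C)(C)C(C)(C)C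
F7 | step 9 | (2E,5S,6Z,8E,12E)-1,14-dihydroxy-3,9,13-trimethyl-6-(prop-1-en-2-yl)tetradeca-2,6,8,12-tetraen-5-yl acetate | C=C(C)/C(=C/C=C(\C)CC/C=C(\C)CO)[C@@H](OC(C)=O)C/C(C)=C/CO
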